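**Retrosynthetic overview**

1. Daucane numbering is used: C1 (ring-fusion C–CH3), C2, C3, C4 (C(OH)i-Pr), C5 (ring-fusion CH), C6 (aroyloxy), C7 (CH2), C8 (=C–CH3), C9, C10 (angeloyloxy). Both esters go on last. C10–O comes from a singlet-oxygen ene transposition of a C9=C10 alkene (C8–H to C10–O). C6–O comes from a silyl group on C6 (masked ketone) and a reduction directed by the C4 hydroxyl.
2. Key disconnection: C7–C6 and C5–C1 together, by a rhodium-catalysed intramolecular [5+2] cycloaddition of a silyl alkyne (C5≡C6) with a vinylcyclopropane (C1=C10–C9, cyclopropane C9/C8/C7).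
3. Enabling feature: the seven-membered ring C1–C10–C9–C8–C7–C6–C5 is a five-carbon array (C1, C10, C9, C8, C7) plus a two-carbon unit (C5, C6). C5 is tied to C1 by the three-carbon bridge C2–C3–C4 of the five-membered ring, so an alkyne on C4 reaches the vinylcyclopropane intramolecularly. The C8 methyl makes C9 stereogenic, and C9 then steers the quaternary C1.
4. The precursor comes from a B-alkyl Suzuki coupling (C1–C2) of an (E)-alkenyl iodide carrying the (1R,2R)-2-methylcyclopropane (from (S)-propylene oxide) with an enyne carrying C4 (from asymmetric alkynylation of an α-keto ester).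
5. Ring order: cyclopropane first (temporary ring, step 1), then the five- and seven-membered rings together (step 11).

Key step: step 11

Assumption: in step 6 whichever enantiomer of the amino alcohol ligand delivers the (R)-carbinol 14 is used, and 24 is taken as a commercial compound.

**Route**

Step 1
Reactants: 1 (S)-propylene oxide; 2 triethyl phosphonoacetate
Product: 3 ethyl (1R,2R)-2-methylcyclopropane-1-carboxylate
Conditions: NaH, 1,2-dimethoxyethane, 0 °C then 110 °C (sealed)
Reagents that add atoms: none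
Why: Wadsworth–Emmons cyclopropanation: the phosphonate carbanion opens the epoxide at CH2, the phosphoryl group moves to the alkoxide, and ring closure displaces phosphate with inversion at the methyl-bearing carbon to give the trans ester, so the (S) centre of 1 sets both ring centres as (1R,2R).

Step 2
Reactants: 3 ethyl (1R,2R)-2-methylcyclopropane-1-carboxylate
Product: 5 (1R,2R)-1-(2,2-dibromoethenyl)-2-methylcyclopropane, via aldehyde 4 (not isolated)
Conditions: i-Bu2AlH, CH2Cl2, −78 °C; aqueous work-up, dried solution of 4 used directly; CBr4, PPh3, CH2Cl2, 0 °C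
Reagents that add atoms: carbon tetrabromide, BrC(Br)(Br)Br
Why: Partial ester reduction through a tetrahedral aluminate that is stable at low temperature, then Ramirez dibromo-olefination (first stage of the Corey–Fuchs sequence) of the volatile aldehyde; no stereocentre is touched.

Step 3
Reactants: 5 (1R,2R)-1-(2,2-dibromoethenyl)-2-methylcyclopropane
Product: 7 (1R,2R)-1-methyl-2-(prop-1-yn-1-yl)cyclopropane, via lithium acetylide 6 (not isolated)
Conditions: n-BuLi (2.1 equiv), THF, −78 °C to 0 °C; MeI, −78 °C to rt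
Reagents that add atoms: iodomethane, CI
Why: Second stage of the Corey–Fuchs sequence: bromine–lithium exchange and Fritsch–Buttenberg–Wiechert rearrangement give the lithium acetylide, which is methylated at carbon.

Step 4
Reactants: 7 (1R,2R)-1-methyl-2-(prop-1-yn-1-yl)cyclopropane
Product: 9 (1R,2R)-1-[(E)-2-iodoprop-1-en-1-yl]-2-methylcyclopropane, via alkenylzirconocene chloride 8 (not isolated)
Conditions: Cp2Zr(H)Cl (1.3 equiv), THF, 45 °C; I2, 0 °C
Reagents that add atoms: iodine, II
Why: Schwartz hydrozirconation adds Zr–H syn with zirconium at the less hindered methyl-bearing carbon (equilibrated by the small excess of reagent), and iodinolysis with retention fixes the (E) geometry (iodine trans to the cyclopropane).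

Step 5
Reactants: 10 ethynylmagnesium bromide; 11 benzylchlorodimethylsilane
Product: 12 benzyl(ethynyl)dimethylsilane
Conditions: THF, 0 °C to rt
Reagents that add atoms: none
Why: Substitution at silicon by an alkynyl Grignard reagent; the benzyldimethylsilyl group caps the alkyne and can later be oxidised at silicon.

Step 6
Reactants: 13 ethyl 3-methyl-2-oxobutanoate; 12 benzyl(ethynyl)dimethylsilane
Product: 14 ethyl (R)-4-[benzyl(dimethyl)silyl]-2-hydroxy-2-(propan-2-yl)but-3-ynoate
Conditions: Zn(OTf)2 (20 mol %), threo-3-(tert-butyldimethylsilyloxy)-2-(dimethylamino)-1-(4-nitrophenyl)propan-1-ol (22 mol %, enantiomer chosen for (R)-14), Et3N (30 mol %), toluene, 70 °C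
Reagents that add atoms: none
Why: Catalytic asymmetric alkynylation of an α-keto ester: the zinc acetylide bound to the chiral amino alcohol adds to one face of the ketone, which sets C4 as (R).

Step 7
Reactants: 14 ethyl (R)-4-[benzyl(dimethyl)silyl]-2-hydroxy-2-(propan-2-yl)but-3-ynoate
Product: 15 ethyl (R)-4-[benzyl(dimethyl)silyl]-2-(propan-2-yl)-2-(triethylsilyloxy)but-3-ynoate
Conditions: Et3SiOTf, 2,6-lutidine, CH2Cl2, 0 °C to rt
Reagents that add atoms: triethylsilyl trifluoromethanesulfonate, CC[Si](CC)(CC)OS(=O)(=O)C(F)(F)F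
Why: A silyl triflate with a hindered pyridine base silylates tertiary alcohols, and the ether blocks retro-addition in the following steps.

Step 8
Reactants: 15 ethyl (R)-4-[benzyl(dimethyl)silyl]-2-(propan-2-yl)-2-(triethylsilyloxy)but-3-ynoate
Product: 16 (R)-4-[benzyl(dimethyl)silyl]-2-(propan-2-yl)-2-(triethylsilyloxy)but-3-ynal
Conditions: i-Bu2AlH, CH2Cl2, −78 °C
Reagents that add atoms: none
Why: Reduction of an α-silyloxy ester stops at the aldehyde because the tetrahedral aluminate survives at −78 °C.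

Step 9
Reactants: 16 (R)-4-[benzyl(dimethyl)silyl]-2-(propan-2-yl)-2-(triethylsilyloxy)but-3-ynal
Product: 17 (S)-benzyl(dimethyl)[3-(propan-2-yl)-3-(triethylsilyloxy)pent-4-en-1-yn-1-yl]silane
Conditions: Ph3PCH3Br, KN(SiMe3)2, THF, 0 °C to rt
Reagents that add atoms: methyltriphenylphosphonium bromide, C[P+](c1ccccc1)(c1ccccc1)c1ccccc1.[Br-]
Why: Wittig methylenation of a non-enolisable aldehyde; the descriptor changes from (R) to (S) only because the priorities change.

Step 10
Reactants: 17 (S)-benzyl(dimethyl)[3-(propan-2-yl)-3-(triethylsilyloxy)pent-4-en-1-yn-1-yl]silane; 9 (1R,2R)-1-[(E)-2-iodoprop-1-en-1-yl]-2-methylcyclopropane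
Product: 19 benzyl(dimethyl)[(3R,6E)-6-methyl-7-[(1R,2R)-2-methylcyclopropyl]-3-(propan-2-yl)-3-(triethylsilyloxy)hept-6-en-1-yn-1-yl]silane, via alkylborane 18 (not isolated)
Conditions: 9-BBN, THF, rt; then 9, Pd(dppf)Cl2 (5 mol %), AsPh3, K3PO4 (aq.), THF/DMF, rt
Reagents that add atoms: none
Why: 9-BBN hydroborates the monosubstituted alkene at its terminus much faster than the hindered silyl alkyne, and the B-alkyl Suzuki–Miyaura coupling forms C1–C2 with retention of the (E) geometry (chain trans to the cyclopropane, methyl cis).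

Step 11
Reactants: 19 benzyl(dimethyl)[(3R,6E)-6-methyl-7-[(1R,2R)-2-methylcyclopropyl]-3-(propan-2-yl)-3-(triethylsilyloxy)hept-6-en-1-yn-1-yl]silane
Product: 20 (1R,4R,8R)-6-[benzyl(dimethyl)silyl]-4-(triethylsilyloxy)dauca-5,9-diene
Conditions: RhCl(PPh3)3 (10 mol %), AgOTf (10 mol %), toluene, 110 °C
Reagents that add atoms: none
Why: Monovalent rhodium inserts into the less substituted C9–C7 bond of the vinylcyclopropane to give a σ-alkyl π-allyl rhodacycle, the tethered alkyne inserts at the allyl terminus C1 (C1–C5 bond), and reductive elimination joins C7 to C6. The closest known reaction type is the rhodium-catalysed intramolecular [5+2] cycloaddition of alkyne-tethered vinylcyclopropanes, a class that includes silyl alkynes, 2-substituted cyclopropanes and fully substituted alkene termini. The cyclopentane closes by 5-exo insertion of the alkyne across the C2–C3–C4 tether, and the cycloheptadiene closes by C(sp3)–C(sp2) reductive elimination from the ring-expanded rhodacycle, with C9=C10 held cis by the s-cis reacting conformer. C1 is the only new stereocentre and is set by chirality transfer: the (R) centre C9 decides which face of the allyl unit rhodium occupies and the (E) geometry decides which C1 substituent points inward, so the C1–C5 bond forms on one face only, independent of C4. C8 keeps its configuration and ends with its hydrogen on the face of the C1 methyl group. The step needs opening of C9–C7 rather than C9–C8, which the trans alkyl substituent (primary alkyl–rhodium preferred) and the phosphine-bearing cationic catalyst should secure, and it needs intramolecular alkyne capture, which the three-atom tether through the fully substituted C4 favours.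

Step 12
Reactants: 20 (1R,4R,8R)-6-[benzyl(dimethyl)silyl]-4-(triethylsilyloxy)dauca-5,9-diene
Product: 22 (1R,4R,5R,8R)-4-hydroxydauc-9-en-6-one, via cyclic siloxane 21 (not isolated)
Conditions: Bu4NF, THF, 0 °C; then H2O2 (30 % aq.), KHCO3, MeOH, rt
Reagents that add atoms: hydrogen peroxide, OO
Why: Tamao–Fleming oxidation: fluoride removes the triethylsilyl and benzyl groups, the C4 oxygen closes onto silicon, and peroxide oxidises the C6–Si bond to an enol that ketonises; C5 can equilibrate through the enol under the mildly basic conditions, and the trans-fused ketone (C6 anti to the isopropyl group, O4–H···O=C6 hydrogen bond) should be favoured.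

Step 13
Reactants: 22 (1R,4R,5R,8R)-4-hydroxydauc-9-en-6-one
Product: 23 (1R,4R,5S,6S,8R)-dauc-9-ene-4,6-diol
Conditions: Me4NBH(OAc)3, MeCN/AcOH, −20 °C
Reagents that add atoms: none
Why: Evans–Saksena reduction: the acetoxyborohydride bound to the C4 hydroxyl delivers hydride to the C6 carbonyl from the face of O4, which gives the 1,3-anti diol with C6–OH on the face opposite to O4.

Step 14
Reactants: 23 (1R,4R,5S,6S,8R)-dauc-9-ene-4,6-diol; 24 4-(tert-butyldimethylsilyloxy)benzoic acid
Product: 25 (1R,4R,5S,6S,8R)-4-hydroxydauc-9-en-6-yl 4-(tert-butyldimethylsilyloxy)benzoate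
Conditions: DCC, DMAP (cat.), CH2Cl2, rt
Reagents that add atoms: none
Why: Steglich esterification of the only secondary alcohol; the tertiary C4 hydroxyl does not react.

Step 15
Reactants: 25 (1R,4R,5S,6S,8R)-4-hydroxydauc-9-en-6-yl 4-(tert-butyldimethylsilyloxy)benzoate
Product: 27 (1S,4R,5S,6S,10S)-4,10-dihydroxydauc-8-en-6-yl 4-(tert-butyldimethylsilyloxy)benzoate, via allylic hydroperoxide 26 (not isolated)
Conditions: O2, tetraphenylporphyrin (cat.), visible light, CH2Cl2, 0 °C; then PPh3
Reagents that add atoms: dioxygen, O=O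
Why: Schenck ene reaction: H8 is the only allylic hydrogen and lies on the face of the C1 methyl group, so singlet oxygen bonds to C10 on that face while the double bond moves to C8=C9, and phosphine reduces the hydroperoxide; C10 is therefore set by C8.

Step 16
Reactants: 28 angelic acid; 27 (1S,4R,5S,6S,10S)-4,10-dihydroxydauc-8-en-6-yl 4-(tert-butyldimethylsilyloxy)benzoate
Product: 29 (1S,4R,5S,6S,10S)-10-angeloyloxy-4-hydroxydauc-8-en-6-yl 4-(tert-butyldimethylsilyloxy)benzoate
Conditions: 2,4,6-trichlorobenzoyl chloride, Et3N, toluene, rt; then 27, 80 °C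
Reagents that add atoms: none
Why: Yamaguchi-type mixed-anhydride esterification without a nucleophilic catalyst acylates the hindered allylic alcohol and avoids isomerisation of the angelate to the tiglate; the tertiary hydroxyl is inert.

Step 17
Reactants: 29 (1S,4R,5S,6S,10S)-10-angeloyloxy-4-hydroxydauc-8-en-6-yl 4-(tert-butyldimethylsilyloxy)benzoate
Product: 30 (1S,4R,5S,6S,10S)-10-angeloyloxy-4-hydroxydauc-8-en-6-yl 4-hydroxybenzoate (CNP0273650.10)
Conditions: HF·pyridine, THF, 0 °C
Reagents that add atoms: none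
Why: Fluoride cleaves the aryl silyl ether selectively; both esters, the tertiary alcohol and the alkene should be stable to these conditions.

**Compound list**

1 | (S)-propylene oxide, (2S)-2-methyloxirane | C[C@H]1CO1 | starting material
2 | triethyl phosphonoacetate | CCOC(=O)CP(=O)(OCC)OCC | starting material
3 | ethyl (1R,2R)-2-methylcyclopropane-1-carboxylate | CCOC(=O)[C@@H]1C[C@H]1C | intermediate
4 | (1R,2R)-2-methylcyclopropane-1-carbaldehyde | O=C[C@@H]1C[C@H]1C | intermediate
5 | (1R,2R)-1-(2,2-dibromoethenyl)-2-methylcyclopropane | BrC(Br)=C[C@@H]1C[C@H]1C | intermediate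
6 | lithium 2-[(1R,2R)-2-methylcyclopropyl]ethynide | [Li]C#C[C@@H]1C[C@H]1C | intermediate
7 | (1R,2R)-1-methyl-2-(prop-1-yn-1-yl)cyclopropane | CC#C[C@@H]1C[C@H]1C | intermediate
8 | chlorobis(cyclopentadienyl)[(E)-1-[(1R,2R)-2-methylcyclopropyl]prop-1-en-2-yl]zirconium | C/C(=C\[C@@H]1C[C@H]1C)[Zr](Cl)(C2C=CC=C2)C2C=CC=C2 | intermediate
9 | (1R,2R)-1-[(E)-2-iodoprop-1-en-1-yl]-2-methylcyclopropane | C/C(I)=C\[C@@H]1C[C@H]1C | intermediate
10 | ethynylmagnesium bromide | C#C[Mg]Br | starting material
11 | benzylchlorodimethylsilane | C[Si](C)(Cl)Cc1ccccc1 | starting material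
12 | benzyl(ethynyl)dimethylsilane | C#C[Si](C)(C)Cc1ccccc1 | intermediate
13 | ethyl 3-methyl-2-oxobutanoate | CCOC(=O)C(=O)C(C)C | starting material
14 | ethyl (R)-4-[benzyl(dimethyl)silyl]-2-hydroxy-2-(propan-2-yl)but-3-ynoate | CCOC(=O)[C@](O)(C#C[Si](C)(C)Cc1ccccc1)C(C)C | intermediate
15 | ethyl (R)-4-[benzyl(dimethyl)silyl]-2-(propan-2-yl)-2-(triethylsilyloxy)but-3-ynoate | CCOC(=O)[C@](O[Si](CC)(CC)CC)(C#C[Si](C)(C)Cc1ccccc1)C(C)C | intermediate
16 | (R)-4-[benzyl(dimethyl)silyl]-2-(propan-2-yl)-2-(triethylsilyloxy)but-3-ynal | CC(C)[C@@](O[Si](CC)(CC)CC)(C#C[Si](C)(C)Cc1ccccc1)C=O | intermediate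
17 | (S)-benzyl(dimethyl)[3-(propan-2-yl)-3-(triethylsilyloxy)pent-4-en-1-yn-1-yl]silane | CC(C)[C@@](O[Si](CC)(CC)CC)(C#C[Si](C)(C)Cc1ccccc1)C=C | intermediate
18 | 9-[(3R)-5-[benzyl(dimethyl)silyl]-3-(propan-2-yl)-3-(triethylsilyloxy)pent-4-yn-1-yl]-9-borabicyclo[3.3.1]nonane | CC(C)[C@@](O[Si](CC)(CC)CC)(C#C[Si](C)(C)Cc1ccccc1)CCB1C2CCCC1CCC2 | intermediate
19 | benzyl(dimethyl)[(3R,6E)-6-methyl-7-[(1R,2R)-2-methylcyclopropyl]-3-(propan-2-yl)-3-(triethylsilyloxy)hept-6-en-1-yn-1-yl]silane | CC(C)[C@@](O[Si](CC)(CC)CC)(C#C[Si](C)(C)Cc1ccccc1)CC/C(C)=C/[C@@H]1C[C@H]1C | intermediate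
20 | (1R,4R,8R)-6-[benzyl(dimethyl)silyl]-4-(triethylsilyloxy)dauca-5,9-diene (5-7 fused; C1 methyl, H8 and C4 oxygen on one face) | C1=C[C@H](C)CC([Si](C)(C)Cc3ccccc3)=C2[C@]1(C)CC[C@@]2(O[Si](CC)(CC)CC)C(C)C | intermediate
21 | cyclic siloxane of the dauca-5,9-diene: O4 and C6 bridged by SiMe2 (2,5-dihydro-1,2-oxasilole ring) | C1=C[C@H](C)CC3=C2[C@]1(C)CC[C@@]2(O[Si]3(C)C)C(C)C | intermediate
22 | (1R,4R,5R,8R)-4-hydroxydauc-9-en-6-one (trans-fused; H5 anti to the C1 methyl) | C1=C[C@H](C)CC(=O)[C@@H]2[C@]1(C)CC[C@@]2(O)C(C)C | intermediate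
23 | (1R,4R,5S,6S,8R)-dauc-9-ene-4,6-diol | C1=C[C@H](C)C[C@H](O)[C@@H]2[C@]1(C)CC[C@@]2(O)C(C)C | intermediate
24 | 4-(tert-butyldimethylsilyloxy)benzoic acid | OC(=O)c1ccc(O[Si](C)(C)C(C)(C)C)cc1 | starting material
25 | (1R,4R,5S,6S,8R)-4-hydroxydauc-9-en-6-yl 4-(tert-butyldimethylsilyloxy)benzoate | C1=C[C@H](C)C[C@H](OC(=O)c3ccc(O[Si](C)(C)C(C)(C)C)cc3)[C@@H]2[C@]1(C)CC[C@@]2(O)C(C)C | intermediate
26 | (1S,4R,5S,6S,10S)-10-hydroperoxy-4-hydroxydauc-8-en-6-yl 4-(tert-butyldimethylsilyloxy)benzoate | OO[C@H]1C=C(C)C[C@H](OC(=O)c3ccc(O[Si](C)(C)C(C)(C)C)cc3)[C@@H]2[C@]1(C)CC[C@@]2(O)C(C)C | intermediate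
27 | (1S,4R,5S,6S,10S)-4,10-dihydroxydauc-8-en-6-yl 4-(tert-butyldimethylsilyloxy)benzoate | O[C@H]1C=C(C)C[C@H](OC(=O)c3ccc(O[Si](C)(C)C(C)(C)C)cc3)[C@@H]2[C@]1(C)CC[C@@]2(O)C(C)C | intermediate
28 | angelic acid, (Z)-2-methylbut-2-enoic acid | C/C=C(/C)C(=O)O | starting material
29 | (1S,4R,5S,6S,10S)-10-angeloyloxy-4-hydroxydauc-8-en-6-yl 4-(tert-butyldimethylsilyloxy)benzoate | C/C=C(/C)C(=O)O[C@H]1C=C(C)C[C@H](OC(=O)c3ccc(O[Si](C)(C)C(C)(C)C)cc3)[C@@H]2[C@]1(C)CC[C@@]2(O)C(C)C | intermediate
30 | (1S,4R,5S,6S,10S)-10-angeloyloxy-4-hydroxydauc-8-en-6-yl 4-hydroxybenzoate (CNP0273650.10) | C/C=C(/C)C(=O)O[C@H]1C=C(C)C[C@H](OC(=O)c2ccc(O)cc2)[C@@H]2[C@]1(C)CC[C@@]2(O)C(C)C | target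

**Step count and risks**

Total step count: 17. Longest linear sequence: 13 steps (steps 5 to 17).

Steps most likely to fail:

1. Step 11 (key cycloaddition). Alkyne insertion at the fully substituted alkene terminus may be slowed by the bulky benzyldimethylsilyl group. That would leave time for ionisation of the tertiary propargylic silyl ether by the cationic catalyst or for opening of the more substituted cyclopropane bond. The fallback sets out from 19. Bu4NF (THF, rt) removes both silyl groups to give the enynol (3R,6E)-6-methyl-7-[(1R,2R)-2-methylcyclopropyl]-3-(propan-2-yl)hept-6-en-1-yn-3-ol F1. This unhindered terminal alkyne is cyclised with the neutral catalyst [Rh(CO)2Cl]2 (ClCH2CH2Cl, 80 °C) to the dienol (1R,4R,8R)-dauca-5,9-dien-4-ol F2. The C4 hydroxyl then directs VO(acac)2/t-BuOOH epoxidation to the allylic C5=C6 bond only, giving the epoxy alcohol F3 with the epoxide on the hydroxyl face. Cp2TiCl (trivalent titanium, from Cp2TiCl2 and Mn dust) with 1,4-cyclohexadiene opens F3 by the Nugent–RajanBabu reductive opening to the tertiary C5 radical, which should take hydrogen on the face away from the titanium alkoxide at C6 and give the trans-fused 6-epi diol F4. Dess–Martin oxidation of F4 gives 22, where the route is rejoined. This detour also replaces the silane oxidation of step 12, whose C5 configuration rests on an equilibration that is argued but not certain.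

2. Step 15 (singlet-oxygen ene reaction). Oxygen must bond to C10 on the face of the neighbouring C1 methyl group, so the ene reaction may be slow and photo-oxidative degradation may compete, or H8 may not reach the alignment needed for abstraction. The fallback sets out from 25. mCPBA (NaHCO3, CH2Cl2) should epoxidise the only alkene on the face away from the C1 methyl to give the 9,10-epoxide F5. PhSeSePh/NaBH4 (EtOH) opens F5 at the less hindered C9 to give the hydroxy selenide F6. H2O2 gives the selenoxide F7, which eliminates syn toward H8 to give the 10-epimer of 27, allylic alcohol F8. Dess–Martin oxidation gives the enone F9, and Luche reduction (NaBH4, CeCl3·7H2O, MeOH, −78 °C), with hydride arriving anti to the C1 methyl, should give 27, where the route is rejoined.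

3. Step 16 (angeloylation). The angelate may isomerise to the tiglate, or acylation of the hindered allylic alcohol next to the quaternary C1 may be incomplete. The fallback sets out from 27. Esterification with 2-[bis(2,2,2-trifluoroethoxy)phosphoryl]propanoic acid (DCC, DMAP, CH2Cl2) gives the phosphonopropionate ester F10. A Still–Gennari olefination of F10 with acetaldehyde (KN(SiMe3)2, 18-crown-6, THF, −78 °C) builds the (Z)-2-methylbut-2-enoate on the molecule and comes back to the route at 29.

Further compounds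
F1 | step 11 | (3R,6E)-6-methyl-7-[(1R,2R)-2-methylcyclopropyl]-3-(propan-2-yl)hept-6-en-1-yn-3-ol | CC(C)[C@@](O)(C#C)CC/C(C)=C/[C@@H]1C[C@H]1C
F2 | step 11 | (1R,4R,8R)-dauca-5,9-dien-4-ol | C1=C[C@H](C)CC=C2[C@]1(C)CC[C@@]2(O)C(C)C
F3 | step 11 | 5,6-epoxydauc-9-en-4-ol, epoxide oxygen on the face of the C4 hydroxyl and C1 methyl | C1=C[C@H](C)C[C@H]3O[C@@]32[C@]1(C)CC[C@@]2(O)C(C)C
F4 | step 11 | (1R,4R,5S,6R,8R)-dauc-9-ene-4,6-diol (6-epimer of 23) | C1=C[C@H](C)C[C@@H](O)[C@@H]2[C@]1(C)CC[C@@]2(O)C(C)C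
F5 | step 15 | 9,10-epoxide of 25, epoxide oxygen on the face opposite to the C1 methyl | O1[C@@H]2[C@H]1[C@H](C)C[C@H](OC(=O)c4ccc(O[Si](C)(C)C(C)(C)C)cc4)[C@@H]3[C@]2(C)CC[C@@]3(O)C(C)C
F6 | step 15 | 4,10-dihydroxy-9-(phenylselanyl)daucan-6-yl 4-(tert-butyldimethylsilyloxy)benzoate, C10–OH and C9–Se trans | O[C@@H]1[C@@H]([Se]c4ccccc4)[C@H](C)C[C@H](OC(=O)c5ccc(O[Si](C)(C)C(C)(C)C)cc5)[C@@H]2[C@]1(C)CC[C@@]2(O)C(C)C
F7 | step 15 | selenoxide of F6 | O[C@@H]1[C@@H]([Se](=O)c4ccccc4)[C@H](C)C[C@H](OC(=O)c5ccc(O[Si](C)(C)C(C)(C)C)cc5)[C@@H]2[C@]1(C)CC[C@@]2(O)C(C)C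
F8 | step 15 | (1S,4R,5S,6S,10R)-4,10-dihydroxydauc-8-en-6-yl 4-(tert-butyldimethylsilyloxy)benzoate (10-epimer of 27) | O[C@@H]1C=C(C)C[C@H](OC(=O)c3ccc(O[Si](C)(C)C(C)(C)C)cc3)[C@@H]2[C@]1(C)CC[C@@]2(O)C(C)C
F9 | step 15 | (1S,4R,5S,6S)-4-hydroxy-10-oxodauc-8-en-6-yl 4-(tert-butyldimethylsilyloxy)benzoate | O=C1C=C(C)C[C@H](OC(=O)c3ccc(O[Si](C)(C)C(C)(C)C)cc3)[C@@H]2[C@]1(C)CC[C@@]2(O)C(C)C
F10 | step 16 | (1S,4R,5S,6S,10S)-10-{2-[bis(2,2,2-trifluoroethoxy)phosphoryl]propanoyloxy}-4-hydroxydauc-8-en-6-yl 4-(tert-butyldimethylsilyloxy)benzoate | CC(C(=O)O[C@H]1C=C(C)C[C@H](OC(=O)c3ccc(O[Si](C)(C)C(C)(C)C)cc3)[C@@H]2[C@]1(C)CC[C@@]2(O)C(C)C)P(=O)(OCC(F)(F)F)OCC(F)(F)F
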